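The target is cut at the bond between the methylene carbon and C-1 of ring B (the catechol ring without a methyl group). Both halves contain the same (S)-3-(1,2,2-trimethylcyclopentyl)veratrole, so one Pd-catalysed asymmetric conjugate addition serves both quaternary centres. The key step exploits that ring B C-1 is the only ring carbon flanked by two CH positions: sterically governed Ir borylation marks it, and a Pd-catalysed sp3–sp2 Suzuki–Miyaura coupling joins this arylboronate to the benzyl chloride of ring A (the methylated ring). That chloride comes from the same boronate by methylation and chloromethylation at the only open ring A carbon, between the methoxy-bearing and the methyl-bearing carbon. BBr3 then frees the four hydroxyls.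

Key step: step 9

Assumption: the sense of induction usual for Pd/t-BuPyOx additions to 3-methylcycloalkenones ((S)-ligand giving the (R)-3-aryl-3-methyl ketone) is taken to hold for the ortho-methoxyaryl group, hence the (R)-ligand in step 1. The geometry at the quaternary carbon is never touched afterwards; the changes of its descriptor (S, R, S) along the route come from CIP priorities only.

Step 1
Reactants: 1 (2,3-dimethoxyphenyl)boronic acid; 2 3-methylcyclopent-2-en-1-one
Product: 3 (S)-3-(2,3-dimethoxyphenyl)-3-methylcyclopentan-1-one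
Conditions: Pd(OCOCF3)2 (5 mol %), (R)-t-BuPyOx (6 mol %), NH4PF6 (30 mol %), H2O (5 equiv), ClCH2CH2Cl, 40 °C
Reagents that add atoms: none
Why: Pd(II)/pyridine-oxazoline-catalysed asymmetric conjugate addition of an arylboronic acid to a β-substituted cyclic enone (transmetalation, face-selective insertion of the enone into the aryl–Pd bond, protonolysis of the Pd enolate); the chiral ligand selects the enone face and so sets the quaternary stereocentre as (S).

Step 2
Reactants: 3 (S)-3-(2,3-dimethoxyphenyl)-3-methylcyclopentan-1-one
Product: 5 (R)-4-(2,3-dimethoxyphenyl)-4-methylcyclopent-2-en-1-one, via trimethylsilyl enol ether 4 (not isolated)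
Conditions: LDA, THF, −78 °C, then TMSCl; crude 4, Pd(OAc)2 (10 mol %), O2 (1 atm), DMSO, rt
Reagents that add atoms: chlorotrimethylsilane, C[Si](C)(C)Cl (silyl group of 4 only)
Why: Saegusa–Ito oxidation in its aerobic catalytic form: kinetic enolisation at the α-CH2 remote from the quaternary carbon, O-silylation, then Pd(II) enolate formation and β-hydride elimination; only the C4–C5 bond can be desaturated because C3 is quaternary, and the stereocentre is not involved.

Step 3
Reactants: 5 (R)-4-(2,3-dimethoxyphenyl)-4-methylcyclopent-2-en-1-one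
Product: 7 (R)-4-(2,3-dimethoxyphenyl)-4,5,5-trimethylcyclopent-2-en-1-one, via monomethyl enone 6 (not isolated)
Conditions: NaH (3 equiv), MeI (4 equiv), THF/DMF, 0 °C → rt
Reagents that add atoms: iodomethane, CI
Why: exhaustive α'-alkylation of the cross-conjugated enolate; C5 is the only carbon that can be deprotonated (the γ-carbon C4 is quaternary), so both methyl groups should end on the carbon next to the stereocentre.

Step 4
Reactants: 7 (R)-4-(2,3-dimethoxyphenyl)-4,5,5-trimethylcyclopent-2-en-1-one
Product: 8 (R)-3-(2,3-dimethoxyphenyl)-2,2,3-trimethylcyclopentan-1-one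
Conditions: H2 (1 atm), 10% Pd/C, EtOAc, rt
Reagents that add atoms: none
Why: heterogeneous catalytic hydrogenation of the disubstituted enone C=C; ketone, arene and methyl ethers are inert under these conditions and no stereocentre is formed.

Step 5
Reactants: 8 (R)-3-(2,3-dimethoxyphenyl)-2,2,3-trimethylcyclopentan-1-one
Product: 10 (S)-1,2-dimethoxy-3-(1,2,2-trimethylcyclopentyl)benzene, via hydrazone 9 (not isolated)
Conditions: N2H4·H2O, KOH, diethylene glycol, 130 °C, then 200 °C with removal of H2O
Reagents that add atoms: hydrazine, NN (nitrogen atoms of 9 only)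
Why: Wolff–Kishner reduction (Huang-Minlon procedure): hydrazone formation and base-induced loss of N2 turn C=O into CH2; the quaternary stereocentre has no α-hydrogen and cannot epimerise.

Step 6
Reactants: 10 (S)-1,2-dimethoxy-3-(1,2,2-trimethylcyclopentyl)benzene
Product: 11 2-{3,4-dimethoxy-5-[(1S)-1,2,2-trimethylcyclopentyl]phenyl}-4,4,5,5-tetramethyl-1,3,2-dioxaborolane
Conditions: B2pin2 (1.0 equiv), [Ir(OMe)(cod)]2 (1.5 mol %), dtbpy (3 mol %), THF, 80 °C
Reagents that add atoms: bis(pinacolato)diboron, CC1(C)OB(OC1(C)C)B1OC(C)(C)C(C)(C)O1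
Why: Ir-catalysed aromatic C–H borylation is sterically controlled: of the three ring CH groups, C4 lies next to the quaternary carbon and C6 next to OMe, so boron should go to C5, the only CH with two CH neighbours (the future ring B C-1).

Step 7
Reactants: 11 arylboronate (about half of the batch; the rest is kept for step 9)
Product: 12 1,2-dimethoxy-5-methyl-3-[(1S)-1,2,2-trimethylcyclopentyl]benzene
Conditions: MeI, Pd2(dba)3 (2.5 mol %), P(o-tol)3 (10 mol %), K2CO3, DMF/H2O (9:1), 60 °C
Reagents that add atoms: iodomethane, CI
Why: Suzuki–Miyaura coupling of an arylboronic ester with iodomethane (oxidative addition of MeI, transmetalation, reductive elimination) puts the ring A methyl group on the borylated carbon.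

Step 8
Reactants: 12 1,2-dimethoxy-5-methyl-3-[(1S)-1,2,2-trimethylcyclopentyl]benzene
Product: 14 2-(chloromethyl)-3,4-dimethoxy-1-methyl-5-[(1S)-1,2,2-trimethylcyclopentyl]benzene, via benzylic alcohol 13 (not isolated)
Conditions: (CH2O)n, HCl (gas), ZnCl2 (cat.), AcOH, 40 °C
Reagents that add atoms: paraformaldehyde (as formaldehyde), C=O; hydrogen chloride, Cl
Why: Blanc chloromethylation (electrophilic aromatic substitution by protonated formaldehyde, then OH→Cl exchange of the benzylic alcohol): the ring carbon between the OMe-bearing and the methyl-bearing carbon is the only one an electrophile can reach, the other CH being wedged between the methyl group and the quaternary carbon.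

Step 9
Reactants: 14 2-(chloromethyl)-3,4-dimethoxy-1-methyl-5-[(1S)-1,2,2-trimethylcyclopentyl]benzene; 11 2-{3,4-dimethoxy-5-[(1S)-1,2,2-trimethylcyclopentyl]phenyl}-4,4,5,5-tetramethyl-1,3,2-dioxaborolane
Product: 15 2-({3,4-dimethoxy-5-[(1S)-1,2,2-trimethylcyclopentyl]phenyl}methyl)-3,4-dimethoxy-1-methyl-5-[(1S)-1,2,2-trimethylcyclopentyl]benzene
Conditions: PdCl2(dppf) (5 mol %), Cs2CO3 (3 equiv), THF/H2O (10:1), 70 °C
Reagents that add atoms: none
Why: Suzuki–Miyaura sp3–sp2 coupling: Pd(0) adds oxidatively to the benzylic C–Cl bond of 14, the aryl group of 11 is transferred from the base-activated boronate to Pd, and reductive elimination forms the CH2–aryl bond at the carbon that carried boron. The closest known reaction type is the Pd-catalysed coupling of benzyl halides with arylboronic acids and esters to give diarylmethanes. No ring is closed and no stereocentre is formed; both quaternary centres are remote from the reacting atoms and cannot epimerise. The step needs site fidelity on the methyl-free ring and cross-coupling over homocoupling or hydrolysis: the first is fixed by the C–B bond placed in step 6, the second is favoured because the benzyl–Pd intermediate has no β-hydrogen and the boronate, free of ortho substituents, should transmetalate quickly. The bidentate ferrocenyl phosphine and the small amount of water are chosen to keep solvolysis of the electron-rich chloride slow relative to oxidative addition.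

Step 10
Reactants: 15 tetramethyl ether of the target
Product: 17 3-({3,4-dihydroxy-5-[(1S)-1,2,2-trimethylcyclopentyl]phenyl}methyl)-4-methyl-6-[(1S)-1,2,2-trimethylcyclopentyl]benzene-1,2-diol (CNP0137546.1), via bis(bromodioxaborole) ester 16 (not isolated)
Conditions: BBr3 (8 equiv), CH2Cl2, −78 °C → rt; then degassed H2O, 0 °C
Reagents that add atoms: boron tribromide, BrB(Br)Br (boron and bromine of 16 only)
Why: Lewis-acid ether cleavage: BBr3 coordinates each methoxy oxygen and bromide removes the methyl group by SN2, each catechol ending as a cyclic bromoboronate that water hydrolyses on work-up; C–C bonds and the quaternary stereocentres are not affected, and degassed work-up protects the catechols from air oxidation.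

Compound list
1 | (2,3-dimethoxyphenyl)boronic acid | COc1cccc(B(O)O)c1OC | starting material
2 | 3-methylcyclopent-2-en-1-one | CC1=CC(=O)CC1 | starting material
3 | (S)-3-(2,3-dimethoxyphenyl)-3-methylcyclopentan-1-one | COc1cccc([C@@]2(C)CCC(=O)C2)c1OC | intermediate
4 | trimethyl{[(4S)-4-(2,3-dimethoxyphenyl)-4-methylcyclopent-1-en-1-yl]oxy}silane | COc1cccc([C@@]2(C)CC=C(O[Si](C)(C)C)C2)c1OC | intermediate (not isolated)
5 | (R)-4-(2,3-dimethoxyphenyl)-4-methylcyclopent-2-en-1-one | COc1cccc([C@@]2(C)C=CC(=O)C2)c1OC | intermediate
6 | (4S)-4-(2,3-dimethoxyphenyl)-4,5-dimethylcyclopent-2-en-1-one, both C5 epimers | COc1cccc([C@@]2(C)C=CC(=O)C2C)c1OC | intermediate (not isolated)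
7 | (R)-4-(2,3-dimethoxyphenyl)-4,5,5-trimethylcyclopent-2-en-1-one | COc1cccc([C@@]2(C)C=CC(=O)C2(C)C)c1OC | intermediate
8 | (R)-3-(2,3-dimethoxyphenyl)-2,2,3-trimethylcyclopentan-1-one | COc1cccc([C@@]2(C)CCC(=O)C2(C)C)c1OC | intermediate
9 | [(3S)-3-(2,3-dimethoxyphenyl)-2,2,3-trimethylcyclopentylidene]hydrazine | COc1cccc([C@@]2(C)CCC(=NN)C2(C)C)c1OC | intermediate (not isolated)
10 | (S)-1,2-dimethoxy-3-(1,2,2-trimethylcyclopentyl)benzene | COc1cccc([C@@]2(C)CCCC2(C)C)c1OC | intermediate
11 | 2-{3,4-dimethoxy-5-[(1S)-1,2,2-trimethylcyclopentyl]phenyl}-4,4,5,5-tetramethyl-1,3,2-dioxaborolane | COc1cc(B2OC(C)(C)C(C)(C)O2)cc([C@@]3(C)CCCC3(C)C)c1OC | intermediate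
12 | 1,2-dimethoxy-5-methyl-3-[(1S)-1,2,2-trimethylcyclopentyl]benzene | COc1cc(C)cc([C@@]2(C)CCCC2(C)C)c1OC | intermediate
13 | {2,3-dimethoxy-6-methyl-4-[(1S)-1,2,2-trimethylcyclopentyl]phenyl}methanol | COc1c(CO)c(C)cc([C@@]2(C)CCCC2(C)C)c1OC | intermediate (not isolated)
14 | 2-(chloromethyl)-3,4-dimethoxy-1-methyl-5-[(1S)-1,2,2-trimethylcyclopentyl]benzene | COc1c(CCl)c(C)cc([C@@]2(C)CCCC2(C)C)c1OC | intermediate
15 | 2-({3,4-dimethoxy-5-[(1S)-1,2,2-trimethylcyclopentyl]phenyl}methyl)-3,4-dimethoxy-1-methyl-5-[(1S)-1,2,2-trimethylcyclopentyl]benzene | COc1cc(Cc2c(C)cc([C@@]3(C)CCCC3(C)C)c(OC)c2OC)cc([C@@]4(C)CCCC4(C)C)c1OC | intermediate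
16 | bis(cyclic bromoboronate) of 17, each catechol bridged as a 2-bromo-1,3,2-benzodioxaborole, both cyclopentyl centres (S) | Cc1cc([C@@]2(C)CCCC2(C)C)c3OB(Br)Oc3c1Cc1cc4OB(Br)Oc4c([C@@]2(C)CCCC2(C)C)c1 | intermediate (not isolated)
17 | 3-({3,4-dihydroxy-5-[(1S)-1,2,2-trimethylcyclopentyl]phenyl}methyl)-4-methyl-6-[(1S)-1,2,2-trimethylcyclopentyl]benzene-1,2-diol | Cc1cc([C@@]2(C)CCCC2(C)C)c(O)c(O)c1Cc1cc(O)c(O)c([C@@]2(C)CCCC2(C)C)c1 | target

Total step count: 10.
Longest linear sequence: 10 steps (1 and 2 to 17). Boronate 11 serves twice, as the precursor of 14 and as the coupling partner in step 9.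

Steps most likely to fail

Step 1. The ortho-methoxy group may slow insertion of the enone into the aryl–Pd bond, so that protodeboronation of 1 outruns addition, and the facial selectivity may drop; any loss of enantiomeric purity here would reappear after step 9 as a diastereomer. The fallback sets out from 2 and returns to the route at 3. Commercial veratrole (COc1ccccc1OC) would be ortho-lithiated with n-BuLi/TMEDA in Et2O to (2,3-dimethoxyphenyl)lithium F1 and transmetalated with Me2AlCl to (2,3-dimethoxyphenyl)dimethylaluminium F2. F2 would then add to 2 under Cu(OTf)2 (5 mol %) and a chiral sulfonate-bearing N-heterocyclic carbene (introduced as its Ag complex) in THF at −30 °C, the carbene enantiomer being chosen to give (S)-3. This is a Cu-catalysed asymmetric conjugate addition of an arylaluminium reagent, a different metal and nucleophile class that tolerates ortho-substituted aryl groups.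

Step 9. Oxidative addition at the benzylic chloride flanked by OMe and methyl may be slow, so that solvolysis of the chloride or homocoupling of either partner competes. The fallback sets out from 12 and 11 and returns at 15; it forms the same bond by carbonyl addition instead of cross-coupling. Rieche formylation of 12 (Cl2CHOMe, TiCl4, CH2Cl2, −78 → 0 °C) should give 2,3-dimethoxy-6-methyl-4-[(1S)-1,2,2-trimethylcyclopentyl]benzaldehyde F3. Bromodeboronation of 11 (CuBr2, MeOH/H2O, 80 °C) should give 5-bromo-1,2-dimethoxy-3-[(1S)-1,2,2-trimethylcyclopentyl]benzene F4. Bromine–lithium exchange (n-BuLi, THF, −78 °C) would convert F4 into {3,4-dimethoxy-5-[(1S)-1,2,2-trimethylcyclopentyl]phenyl}lithium F5, which adds to F3 to give the diarylmethanol F6 as a mixture of carbinol epimers. Ionic hydrogenation (Et3SiH, CF3CO2H, CH2Cl2, 0 °C) then removes the hydroxyl group and gives 15.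

Step 5. Hydrazone formation at the carbonyl next to the gem-dimethyl carbon may be incomplete, and hot KOH may cleave a methyl ether. The fallback sets out from 8 and returns at 10. Deprotonation at the only enolisable position and O-triflation (KHMDS, PhNTf2, THF, −78 °C) should give (4S)-4-(2,3-dimethoxyphenyl)-4,5,5-trimethylcyclopent-1-en-1-yl trifluoromethanesulfonate F7. Hydrogenation over PtO2 (H2, EtOH, rt) would cleave the vinylic C–O bond and saturate the alkene to give 10, without strong base or high temperature.

Further compounds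
F1 | step 1 | (2,3-dimethoxyphenyl)lithium | COc1cccc([Li])c1OC
F2 | step 1 | (2,3-dimethoxyphenyl)dimethylaluminium | COc1cccc([Al](C)C)c1OC
F3 | step 9 | 2,3-dimethoxy-6-methyl-4-[(1S)-1,2,2-trimethylcyclopentyl]benzaldehyde | COc1c(C=O)c(C)cc([C@@]2(C)CCCC2(C)C)c1OC
F4 | step 9 | 5-bromo-1,2-dimethoxy-3-[(1S)-1,2,2-trimethylcyclopentyl]benzene | COc1cc(Br)cc([C@@]2(C)CCCC2(C)C)c1OC
F5 | step 9 | {3,4-dimethoxy-5-[(1S)-1,2,2-trimethylcyclopentyl]phenyl}lithium | COc1cc([Li])cc([C@@]2(C)CCCC2(C)C)c1OC
F6 | step 9 | {3,4-dimethoxy-5-[(1S)-1,2,2-trimethylcyclopentyl]phenyl}{2,3-dimethoxy-6-methyl-4-[(1S)-1,2,2-trimethylcyclopentyl]phenyl}methanol, both carbinol epimers | COc1cc(C(O)c2c(C)cc([C@@]3(C)CCCC3(C)C)c(OC)c2OC)cc([C@@]4(C)CCCC4(C)C)c1OC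
F7 | step 5 | (4S)-4-(2,3-dimethoxyphenyl)-4,5,5-trimethylcyclopent-1-en-1-yl trifluoromethanesulfonate | COc1cccc([C@@]2(C)CC=C(OS(=O)(=O)C(F)(F)F)C2(C)C)c1OC
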